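**Plan** (germacrane numbering: ring C1–C10, lactone carbons C11–C13, ester carbon C14, methyl C15)

- Retrosynthesis: the C8 acrylate, the C9 acetate and the C13 methylene are removed first, then the ten-membered ring is cut at C8–C9. The open chain is cut at C1=C10 (aldol–dehydration), C2–C3 ([3,3] shift), C4–C5 (Grignard addition) and C7–C8 (conjugate addition), back to (S)-5-(hydroxymethyl)furan-2(5H)-one.
- Enabling feature: in the carbocycle C1–C10 (fused at C6–C7 to the γ-lactone), C9–C10–C1 is a 2-(methoxycarbonyl)allyl unit with oxygen on C9, next to the oxygenated C8. A C9 acetal can therefore be reduced to a γ-alkoxyallylchromium that attacks a C8 aldehyde through C9.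
- Forward order: the lactone ring is present from the start; the chain grows by C7–C8, C4–C5, C2–C3 and C1=C10; the carbocycle closes at C8–C9 in step 12; methylene and the two esters follow.
- Stereochemistry: C6 comes from the butenolide, C7 from addition anti to the C6 substituent, E-C4=C5 from the chair Claisen shift, and C8, C9 and the C1=C10 geometry from the ring closure.

Key step: step 12

Remark: step 12 is assumed to give the 8,9-threo isomer drawn; if one of the two new centres formed inverted, its ester could be put on with inversion (Mitsunobu) instead of by acylation.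

**Route**

Step 1
Reactants: 1 (S)-5-(hydroxymethyl)furan-2(5H)-one
Product: 2 (S)-5-{[(tert-butyldimethylsilyl)oxy]methyl}furan-2(5H)-one
Conditions: t-BuMe2SiCl, imidazole, CH2Cl2, 0 °C to rt
Reagents that add atoms: tert-butyldimethylsilyl chloride, CC(C)(C)[Si](C)(C)Cl
Why: Standard silyl ether formation on the primary alcohol gives a bulky C6 substituent that shields one face of the butenolide in step 2.

Step 2
Reactants: 2 (S)-5-{[(tert-butyldimethylsilyl)oxy]methyl}furan-2(5H)-one; 3 1,3-dithiane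
Product: 5 (4S,5S)-5-{[(tert-butyldimethylsilyl)oxy]methyl}-4-(1,3-dithian-2-yl)oxolan-2-one, via 2-lithio-1,3-dithiane 4 (not isolated)
Conditions: 3, n-BuLi, THF, −30 °C; then 2, THF–DMPU, −78 °C; AcOH quench at −78 °C
Reagents that add atoms: none
Why: Michael addition of the sulfur-stabilised carbanion to the butenolide should occur at C7 anti to the silyloxymethyl group on C6, which sets C7 trans to C6 and installs C8 as a masked aldehyde.

Step 3
Reactants: 5 (4S,5S)-5-{[(tert-butyldimethylsilyl)oxy]methyl}-4-(1,3-dithian-2-yl)oxolan-2-one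
Product: 6 (4S,5S)-4-(1,3-dithian-2-yl)-5-(hydroxymethyl)oxolan-2-one
Conditions: HF·pyridine, THF, 0 °C to rt
Reagents that add atoms: none
Why: Fluoride desilylation frees the primary alcohol under mildly acidic conditions that leave the lactone and the dithiane untouched.

Step 4
Reactants: 6 (4S,5S)-4-(1,3-dithian-2-yl)-5-(hydroxymethyl)oxolan-2-one
Product: 7 (2S,3S)-3-(1,3-dithian-2-yl)-5-oxooxolane-2-carbaldehyde
Conditions: SO3·pyridine, DMSO, Et3N, CH2Cl2, 0 °C; used crude
Reagents that add atoms: none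
Why: Parikh–Doering oxidation tolerates thioacetals and should give the C5 aldehyde without epimerising the adjacent C6 centre.

Step 5
Reactants: 7 (2S,3S)-3-(1,3-dithian-2-yl)-5-oxooxolane-2-carbaldehyde
Product: 8 (4S,5S)-4-(1,3-dithian-2-yl)-5-(1-hydroxy-2-methylprop-2-en-1-yl)oxolan-2-one (both carbinol epimers)
Conditions: CH2=C(CH3)MgBr, THF, −78 °C; aq. NH4Cl at −78 °C
Reagents that add atoms: isopropenylmagnesium bromide, C=C(C)[Mg]Br
Why: Grignard addition to the aldehyde is much faster than to the lactone at −78 °C and brings in C4 and C15; the new carbinol centre is lost in step 6, so its configuration does not matter.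

Step 6
Reactants: 8 (4S,5S)-4-(1,3-dithian-2-yl)-5-(1-hydroxy-2-methylprop-2-en-1-yl)oxolan-2-one
Product: 10 (4E)-5-[(2R,3S)-3-(1,3-dithian-2-yl)-5-oxooxolan-2-yl]-N,N,4-trimethylpent-4-enamide, via ketene N,O-acetal 9 (not isolated)
Conditions: MeC(OMe)2NMe2, xylene, 130 °C, methanol distilled off
Reagents that add atoms: N,N-dimethylacetamide dimethyl acetal, COC(C)(OC)N(C)C
Why: Eschenmoser–Claisen rearrangement: the allylic alcohol exchanges into 9, whose chair [3,3] shift with the lactone substituent equatorial forms C2–C3 and the E-C4=C5 double bond.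

Step 7
Reactants: 10 (4E)-5-[(2R,3S)-3-(1,3-dithian-2-yl)-5-oxooxolan-2-yl]-N,N,4-trimethylpent-4-enamide
Product: 11 (4E)-5-[(2R,3S)-3-(1,3-dithian-2-yl)-5-oxooxolan-2-yl]-4-methylpent-4-enal
Conditions: Cp2Zr(H)Cl, THF, rt; aqueous work-up
Reagents that add atoms: none
Why: Chemoselective reduction of a tertiary amide to the aldehyde by the zirconium hydride stops at the hemiaminal stage and is known to spare esters, so the lactone should survive.

Step 8
Reactants: 12 methyl 3,3-dimethoxypropanoate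
Product: 13 methyl 3,3-bis(naphthalen-2-ylmethoxy)propanoate
Conditions: naphthalen-2-ylmethanol (2.2 equiv), pyridinium p-toluenesulfonate (cat.), toluene, 90 °C, reduced pressure
Reagents that add atoms: naphthalen-2-ylmethanol, OCc1ccc2ccccc2c1
Why: Acid-catalysed transacetalisation driven by removal of methanol installs 2-naphthylmethyl groups, which resist benzylic cleavage by Me3SiI better than p-methoxybenzyl groups and are still removed by DDQ.

Step 9
Reactants: 11 (4E)-5-[(2R,3S)-3-(1,3-dithian-2-yl)-5-oxooxolan-2-yl]-4-methylpent-4-enal; 13 methyl 3,3-bis(naphthalen-2-ylmethoxy)propanoate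
Product: 15 methyl (6E)-2-[bis(naphthalen-2-ylmethoxy)methyl]-7-[(2R,3S)-3-(1,3-dithian-2-yl)-5-oxooxolan-2-yl]-3-hydroxy-6-methylhept-6-enoate (diastereomers at C1 and C10), via lithium enolate 14 (not isolated)
Conditions: 13, LiN(i-Pr)2, THF, −78 °C; then 11, −78 °C; AcOH quench at −78 °C
Reagents that add atoms: none
Why: Aldol addition of the ester enolate to the aldehyde at −78 °C should outrun β-alkoxide loss from the enolate and attack on the lactone; both new centres are removed in step 10.

Step 10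
Reactants: 15 methyl (6E)-2-[bis(naphthalen-2-ylmethoxy)methyl]-7-[(2R,3S)-3-(1,3-dithian-2-yl)-5-oxooxolan-2-yl]-3-hydroxy-6-methylhept-6-enoate
Product: 17 methyl (2E,6E)-2-[bis(naphthalen-2-ylmethoxy)methyl]-7-[(2R,3S)-3-(1,3-dithian-2-yl)-5-oxooxolan-2-yl]-6-methylhepta-2,6-dienoate, via mesylate 16 (not isolated)
Conditions: MeSO2Cl, Et3N, CH2Cl2, 0 °C; then DBU, rt
Reagents that add atoms: none
Why: Mesylation and E1cB elimination should give mainly the more stable enoate with C2 trans to the ester, and any geometric isomer can be carried on because step 12 erases this geometry.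

Step 11
Reactants: 17 methyl (2E,6E)-2-[bis(naphthalen-2-ylmethoxy)methyl]-7-[(2R,3S)-3-(1,3-dithian-2-yl)-5-oxooxolan-2-yl]-6-methylhepta-2,6-dienoate
Product: 18 methyl (2E,6E)-2-[bis(naphthalen-2-ylmethoxy)methyl]-7-[(2R,3S)-3-formyl-5-oxooxolan-2-yl]-6-methylhepta-2,6-dienoate
Conditions: MeI, CaCO3, MeCN–H2O, 45 °C; used crude
Reagents that add atoms: water, O
Why: Alkylative thioacetal hydrolysis under buffered, non-oxidising conditions should release the C8 aldehyde while sparing the acetal, the alkenes and the base-sensitive β-acyloxy aldehyde.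

Step 12
Reactants: 18 methyl (2E,6E)-2-[bis(naphthalen-2-ylmethoxy)methyl]-7-[(2R,3S)-3-formyl-5-oxooxolan-2-yl]-6-methylhepta-2,6-dienoate
Product: 21 methyl (3aR,4S,5S,6E,10E,11aR)-4-hydroxy-10-methyl-5-(naphthalen-2-ylmethoxy)-2-oxo-2,3,3a,4,5,8,9,11a-octahydrocyclodeca[b]furan-6-carboxylate, via α-iodo ether 19 (not isolated), via allylchromium 20 (not isolated)
Conditions: CrCl2 (excess), Me3SiI, THF, −30 °C, slow separate addition of 18 and Me3SiI (high dilution); aq. citric acid work-up
Reagents that add atoms: none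
Why: Proposed new method: Me3SiI should ionise the C9 acetal to the α-iodo ether 19, two equivalents of divalent chromium reduce it to the trivalent allylchromium 20 (metal on C1, enol ether C9=C10), and 20 adds through its alkoxy-bearing C9 to the C8 aldehyde in a chromium-bridged six-membered transition state that restores the C1=C10 enoate; the closest known reactions are the CrCl2/Me3SiI γ-alkoxyallylation of aldehydes with acrolein dialkyl acetals and the addition of 2-(alkoxycarbonyl)allylchromium reagents to aldehydes, neither shown intramolecularly on an ester-bearing acetal. The ten-membered ring closes by C8–C9 bond formation with all three allyl carbons inside the ring, whereas attack through C1 would give an eight-membered ring with an exocyclic enol ether and is the regiochemistry these reagents avoid. C8 is controlled by the C7 centre: C6 belongs to the tether and must lie gauche to the forming bond, so C9 should approach anti to the C7–C11 bond and past H7, which gives the 8S configuration. C9 is controlled relative to C8 by the cyclic transition state: the tether joins C2 on C1 to C7 on C8 across the six-membered array, so the aldehyde substituent is expected to sit axial in a boat-like arrangement, which turns the erythro preference of the open-chain reaction into the 8,9-threo (9S) relationship. The C1=C10 geometry (C2 cis to C9) does not depend on that of 18, because C1 is sp3 in 20; it should follow from allylic strain between C2 and the C10 ester and from the lower strain of the cis olefin in the ring. The step needs C9 rather than C1 attack, the threo pair and the cis enoate, and high dilution, low temperature and the 2-naphthylmethyl acetal are chosen to secure a clean closure.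

Step 13
Reactants: 21 methyl (3aR,4S,5S,6E,10E,11aR)-4-hydroxy-10-methyl-5-(naphthalen-2-ylmethoxy)-2-oxo-2,3,3a,4,5,8,9,11a-octahydrocyclodeca[b]furan-6-carboxylate
Product: 22 8-O-triethylsilyl ether of 21 (C8–OSiEt3 and C9–O-naphthalen-2-ylmethyl; configuration unchanged)
Conditions: Et3SiOTf, 2,6-lutidine, CH2Cl2, −78 °C
Reagents that add atoms: triethylsilyl trifluoromethanesulfonate, CC[Si](CC)(CC)OS(=O)(=O)C(F)(F)F
Why: Silylation with the silyl triflate masks the hindered C8 hydroxyl, which could otherwise translactonise onto C12 under the basic conditions of step 14.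

Step 14
Reactants: 22 8-O-triethylsilyl ether of 21
Product: 24 C11-(dimethylaminomethyl) derivative of 22 (C11 epimers), via lithium enolate 23 (not isolated)
Conditions: LiN(i-Pr)2, THF, −78 °C; then Me2N=CH2 I (Eschenmoser's salt), −78 to 0 °C
Reagents that add atoms: N,N-dimethylmethyleneiminium iodide, C=[N+](C)C.[I-]
Why: Kinetic deprotonation of the lactone α-CH2, the most acidic C–H, followed by a Mannich reaction of the enolate installs C13; the C11 configuration is irrelevant because it is removed in step 15.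

Step 15
Reactants: 24 C11-(dimethylaminomethyl) derivative of 22
Product: 26 α-methylene lactone: 22 with C11=C13 exocyclic methylene, via ammonium iodide 25 (not isolated)
Conditions: MeI, MeOH, rt; then aq. NaHCO3, EtOAc, rt
Reagents that add atoms: none
Why: Quaternisation and E1cB (Hofmann-type) loss of trimethylamine from the β-ammonium lactone is the standard mild route to α-methylene lactones.

Step 16
Reactants: 26 α-methylene lactone with C8–OSiEt3 and C9–O-naphthalen-2-ylmethyl
Product: 27 C9 alcohol: 26 with C9–OH (C8–OSiEt3 kept)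
Conditions: DDQ, CH2Cl2–pH 7 buffer, 0 °C to rt
Reagents that add atoms: none
Why: Oxidative cleavage of the electron-rich naphthylmethyl ether by DDQ should free the C9 hydroxyl without touching the silyl ether, the esters or the alkenes.

Step 17
Reactants: 27 C9 alcohol with C8–OSiEt3
Product: 28 C9 acetate: 27 with C9–OAc
Conditions: Ac2O, pyridine, 4-(dimethylamino)pyridine (cat.), CH2Cl2, 0 °C
Reagents that add atoms: acetic anhydride, CC(=O)OC(C)=O
Why: Nucleophile-catalysed acetylation of the allylic alcohol installs the C9 acetate with retention.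

Step 18
Reactants: 28 C9 acetate with C8–OSiEt3
Product: 29 methyl (3aR,4S,5S,6E,10E,11aR)-5-acetoxy-4-hydroxy-10-methyl-3-methylidene-2-oxo-2,3,3a,4,5,8,9,11a-octahydrocyclodeca[b]furan-6-carboxylate
Conditions: HF·pyridine, pyridine, THF, 0 °C
Reagents that add atoms: none
Why: Fluoride desilylation under slightly acidic conditions removes the triethylsilyl group while the neighbouring acetate should not migrate.

Step 19
Reactants: 30 ethyl 2-(hydroxymethyl)acrylate
Product: 31 ethyl 2-({[tert-butyl(dimethyl)silyl]oxy}methyl)prop-2-enoate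
Conditions: t-BuMe2SiCl, imidazole, CH2Cl2, 0 °C
Reagents that add atoms: tert-butyldimethylsilyl chloride, CC(C)(C)[Si](C)(C)Cl
Why: Silyl ether formation masks the allylic alcohol so that the acid cannot self-esterify in step 21.

Step 20
Reactants: 31 ethyl 2-({[tert-butyl(dimethyl)silyl]oxy}methyl)prop-2-enoate
Product: 32 2-({[tert-butyl(dimethyl)silyl]oxy}methyl)prop-2-enoic acid
Conditions: LiOH, THF–H2O, 0 °C; then dilute HCl to pH 4
Reagents that add atoms: lithium hydroxide, [Li+].[OH-]
Why: Ester saponification at low temperature should be faster than conjugate addition of hydroxide to the α-substituted acrylate.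

Step 21
Reactants: 29 C8 alcohol with C9 acetate and α-methylene lactone; 32 2-({[tert-butyl(dimethyl)silyl]oxy}methyl)prop-2-enoic acid
Product: 34 8-O-[2-({[tert-butyl(dimethyl)silyl]oxy}methyl)prop-2-enoyl] ester of 29, via mixed anhydride 33 (not isolated)
Conditions: 32, 2,4,6-trichlorobenzoyl chloride, Et3N, toluene, rt; then 29, 4-(dimethylamino)pyridine, toluene, 0 °C to rt
Reagents that add atoms: none
Why: Yamaguchi esterification through the mixed anhydride and the acylpyridinium ion acylates hindered secondary alcohols with retention at C8.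

Step 22
Reactants: 34 silyl-protected diester
Product: 35 methyl (3aS,4S,5S,6E,10E,11aR)-5-acetoxy-4-{[2-(hydroxymethyl)prop-2-enoyl]oxy}-10-methyl-3-methylidene-2-oxo-2,3,3a,4,5,8,9,11a-octahydrocyclodeca[b]furan-6-carboxylate (target)
Conditions: HF·pyridine, pyridine, THF, 0 °C to rt
Reagents that add atoms: none
Why: Fluoride desilylation of the primary allylic silyl ether under buffered acidic conditions should avoid acyl migration and conjugate addition to the two acrylate units.

**Compound list**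

1 | (S)-5-(hydroxymethyl)furan-2(5H)-one | O=C1C=C[C@@H](CO)O1 | starting material
2 | (S)-5-{[(tert-butyldimethylsilyl)oxy]methyl}furan-2(5H)-one | O=C1C=C[C@@H](CO[Si](C)(C)C(C)(C)C)O1 | intermediate
3 | 1,3-dithiane | C1CSCSC1 | starting material
4 | 2-lithio-1,3-dithiane (formed in the flask) | [Li]C1SCCCS1 | intermediate
5 | (4S,5S)-5-{[(tert-butyldimethylsilyl)oxy]methyl}-4-(1,3-dithian-2-yl)oxolan-2-one (trans) | S1CCCSC1[C@H]1CC(=O)O[C@@H]1CO[Si](C)(C)C(C)(C)C | intermediate
6 | (4S,5S)-4-(1,3-dithian-2-yl)-5-(hydroxymethyl)oxolan-2-one | S1CCCSC1[C@H]1CC(=O)O[C@@H]1CO | intermediate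
7 | (2S,3S)-3-(1,3-dithian-2-yl)-5-oxooxolane-2-carbaldehyde | S1CCCSC1[C@H]1CC(=O)O[C@@H]1C=O | intermediate
8 | (4S,5S)-4-(1,3-dithian-2-yl)-5-(1-hydroxy-2-methylprop-2-en-1-yl)oxolan-2-one, both carbinol epimers | S1CCCSC1[C@H]1CC(=O)O[C@@H]1C(O)C(C)=C | intermediate
9 | ketene N,O-acetal, the 1-(dimethylamino)vinyl ether of 8 (formed in the flask) | S1CCCSC1[C@H]1CC(=O)O[C@@H]1C(OC(=C)N(C)C)C(C)=C | intermediate
10 | (4E)-5-[(2R,3S)-3-(1,3-dithian-2-yl)-5-oxooxolan-2-yl]-N,N,4-trimethylpent-4-enamide | S1CCCSC1[C@H]1CC(=O)O[C@@H]1/C=C(\C)CCC(=O)N(C)C | intermediate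
11 | (4E)-5-[(2R,3S)-3-(1,3-dithian-2-yl)-5-oxooxolan-2-yl]-4-methylpent-4-enal | S1CCCSC1[C@H]1CC(=O)O[C@@H]1/C=C(\C)CCC=O | intermediate
12 | methyl 3,3-dimethoxypropanoate | COC(CC(=O)OC)OC | starting material
13 | methyl 3,3-bis(naphthalen-2-ylmethoxy)propanoate | COC(=O)CC(OCc1ccc2ccccc2c1)OCc1ccc2ccccc2c1 | intermediate
14 | lithium enolate of 13 (formed in the flask) | COC(O[Li])=CC(OCc1ccc2ccccc2c1)OCc1ccc2ccccc2c1 | intermediate
15 | methyl (6E)-2-[bis(naphthalen-2-ylmethoxy)methyl]-7-[(2R,3S)-3-(1,3-dithian-2-yl)-5-oxooxolan-2-yl]-3-hydroxy-6-methylhept-6-enoate, diastereomers at C1 and C10 | S1CCCSC1[C@H]1CC(=O)O[C@@H]1/C=C(\C)CCC(O)C(C(=O)OC)C(OCc1ccc2ccccc2c1)OCc1ccc2ccccc2c1 | intermediate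
16 | C1 methanesulfonate of 15 (formed in the flask) | S1CCCSC1[C@H]1CC(=O)O[C@@H]1/C=C(\C)CCC(OS(C)(=O)=O)C(C(=O)OC)C(OCc1ccc2ccccc2c1)OCc1ccc2ccccc2c1 | intermediate
17 | methyl (2E,6E)-2-[bis(naphthalen-2-ylmethoxy)methyl]-7-[(2R,3S)-3-(1,3-dithian-2-yl)-5-oxooxolan-2-yl]-6-methylhepta-2,6-dienoate | S1CCCSC1[C@H]1CC(=O)O[C@@H]1/C=C(\C)CC/C=C(/C(=O)OC)C(OCc1ccc2ccccc2c1)OCc1ccc2ccccc2c1 | intermediate
18 | methyl (2E,6E)-2-[bis(naphthalen-2-ylmethoxy)methyl]-7-[(2R,3S)-3-formyl-5-oxooxolan-2-yl]-6-methylhepta-2,6-dienoate | O=C[C@H]1CC(=O)O[C@@H]1/C=C(\C)CC/C=C(/C(=O)OC)C(OCc1ccc2ccccc2c1)OCc1ccc2ccccc2c1 | intermediate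
19 | α-iodo ether: 18 with C9 bearing iodine and one naphthalen-2-ylmethoxy group (formed in the flask) | O=C[C@H]1CC(=O)O[C@@H]1/C=C(\C)CC/C=C(/C(=O)OC)C(I)OCc1ccc2ccccc2c1 | intermediate
20 | γ-alkoxyallylchromium: dichlorochromium (trivalent) on C1, enol ether C9=C10 (formed in the flask) | O=C[C@H]1CC(=O)O[C@@H]1/C=C(\C)CCC([Cr](Cl)Cl)C(C(=O)OC)=COCc1ccc2ccccc2c1 | intermediate
21 | methyl (3aR,4S,5S,6E,10E,11aR)-4-hydroxy-10-methyl-5-(naphthalen-2-ylmethoxy)-2-oxo-2,3,3a,4,5,8,9,11a-octahydrocyclodeca[b]furan-6-carboxylate | O[C@H]1[C@H]2CC(=O)O[C@@H]2/C=C(\C)CC/C=C(/C(=O)OC)[C@@H]1OCc1ccc2ccccc2c1 | intermediate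
22 | methyl (3aS,4S,5S,6E,10E,11aR)-10-methyl-5-(naphthalen-2-ylmethoxy)-2-oxo-4-[(triethylsilyl)oxy]-2,3,3a,4,5,8,9,11a-octahydrocyclodeca[b]furan-6-carboxylate | CC[Si](CC)(CC)O[C@H]1[C@H]2CC(=O)O[C@@H]2/C=C(\C)CC/C=C(/C(=O)OC)[C@@H]1OCc1ccc2ccccc2c1 | intermediate
23 | lithium enolate of the lactone of 22 (formed in the flask) | CC[Si](CC)(CC)O[C@H]1[C@H]2C=C(O[Li])O[C@@H]2/C=C(\C)CC/C=C(/C(=O)OC)[C@@H]1OCc1ccc2ccccc2c1 | intermediate
24 | 22 with a dimethylaminomethyl group on C11 (position 3 of the lactone), C11 epimers | CC[Si](CC)(CC)O[C@H]1[C@H]2C(CN(C)C)C(=O)O[C@@H]2/C=C(\C)CC/C=C(/C(=O)OC)[C@@H]1OCc1ccc2ccccc2c1 | intermediate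
25 | trimethylammonium iodide from 24 (formed in the flask) | CC[Si](CC)(CC)O[C@H]1[C@H]2C(C[N+](C)(C)C)C(=O)O[C@@H]2/C=C(\C)CC/C=C(/C(=O)OC)[C@@H]1OCc1ccc2ccccc2c1.[I-] | intermediate
26 | methyl (3aS,4S,5S,6E,10E,11aR)-10-methyl-3-methylidene-5-(naphthalen-2-ylmethoxy)-2-oxo-4-[(triethylsilyl)oxy]-2,3,3a,4,5,8,9,11a-octahydrocyclodeca[b]furan-6-carboxylate | CC[Si](CC)(CC)O[C@H]1[C@H]2C(=C)C(=O)O[C@@H]2/C=C(\C)CC/C=C(/C(=O)OC)[C@@H]1OCc1ccc2ccccc2c1 | intermediate
27 | methyl (3aS,4S,5S,6E,10E,11aR)-5-hydroxy-10-methyl-3-methylidene-2-oxo-4-[(triethylsilyl)oxy]-2,3,3a,4,5,8,9,11a-octahydrocyclodeca[b]furan-6-carboxylate | CC[Si](CC)(CC)O[C@H]1[C@H]2C(=C)C(=O)O[C@@H]2/C=C(\C)CC/C=C(/C(=O)OC)[C@@H]1O | intermediate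
28 | methyl (3aS,4S,5S,6E,10E,11aR)-5-acetoxy-10-methyl-3-methylidene-2-oxo-4-[(triethylsilyl)oxy]-2,3,3a,4,5,8,9,11a-octahydrocyclodeca[b]furan-6-carboxylate | CC[Si](CC)(CC)O[C@H]1[C@H]2C(=C)C(=O)O[C@@H]2/C=C(\C)CC/C=C(/C(=O)OC)[C@@H]1OC(C)=O | intermediate
29 | methyl (3aR,4S,5S,6E,10E,11aR)-5-acetoxy-4-hydroxy-10-methyl-3-methylidene-2-oxo-2,3,3a,4,5,8,9,11a-octahydrocyclodeca[b]furan-6-carboxylate | O[C@H]1[C@H]2C(=C)C(=O)O[C@@H]2/C=C(\C)CC/C=C(/C(=O)OC)[C@@H]1OC(C)=O | intermediate
30 | ethyl 2-(hydroxymethyl)acrylate | C=C(CO)C(=O)OCC | starting material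
31 | ethyl 2-({[tert-butyl(dimethyl)silyl]oxy}methyl)prop-2-enoate | C=C(CO[Si](C)(C)C(C)(C)C)C(=O)OCC | intermediate
32 | 2-({[tert-butyl(dimethyl)silyl]oxy}methyl)prop-2-enoic acid | C=C(CO[Si](C)(C)C(C)(C)C)C(=O)O | intermediate
33 | mixed anhydride of 32 with 2,4,6-trichlorobenzoic acid (formed in the flask) | C=C(CO[Si](C)(C)C(C)(C)C)C(=O)OC(=O)c1c(Cl)cc(Cl)cc1Cl | intermediate
34 | methyl (3aS,4S,5S,6E,10E,11aR)-5-acetoxy-4-{[2-({[tert-butyl(dimethyl)silyl]oxy}methyl)prop-2-enoyl]oxy}-10-methyl-3-methylidene-2-oxo-2,3,3a,4,5,8,9,11a-octahydrocyclodeca[b]furan-6-carboxylate | C=C(CO[Si](C)(C)C(C)(C)C)C(=O)O[C@H]1[C@H]2C(=C)C(=O)O[C@@H]2/C=C(\C)CC/C=C(/C(=O)OC)[C@@H]1OC(C)=O | intermediate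
35 | methyl (3aS,4S,5S,6E,10E,11aR)-5-acetoxy-4-{[2-(hydroxymethyl)prop-2-enoyl]oxy}-10-methyl-3-methylidene-2-oxo-2,3,3a,4,5,8,9,11a-octahydrocyclodeca[b]furan-6-carboxylate | C=C(CO)C(=O)O[C@H]1[C@H]2C(=C)C(=O)O[C@@H]2/C=C(\C)CC/C=C(/C(=O)OC)[C@@H]1OC(C)=O | target

**Step count**

Total steps: 22. Longest linear sequence: 19 steps (steps 1–7, 9–18, 21 and 22); steps 8, 19 and 20 prepare the two side fragments.

**Steps most likely to fail**

1. Step 12 (ring closure). The acetal may ionise too slowly next to the electron-poor enoate, the allylchromium may be protonated or add through C1, or the closure may give the erythro pair. The fallback sets out from 18 and returns at 29. It closes the same C8–C9 bond by a pinacol coupling with low-valent titanium, a known route to ten-membered 1,2-diols that favours the trans diol in rings of this size.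
   - Mild acid hydrolysis of the acetal (aq. CF3CO2H, CH2Cl2, 0 °C) would give methyl (2E,6E)-2-formyl-7-[(2R,3S)-3-formyl-5-oxooxolan-2-yl]-6-methylhepta-2,6-dienoate F1.
   - Slow addition of F1 to TiCl3(DME)1.5 and zinc–copper couple in DME at room temperature should give the 8,9-diol F2, from which the (8S,9S) isomer would be separated.
   - Et3SiOTf and 2,6-lutidine would give the bis(triethylsilyl) ether F3.
   - The methylenation of steps 14 and 15 would then give the Mannich base F4, its methiodide F5 and the α-methylene lactone F6.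
   - HF·pyridine would give the α-methylene lactone diol F7.
   - Acetylation of the allylic, less hindered C9 hydroxyl (AcCl, 2,4,6-collidine, CH2Cl2, −78 °C) would give 29.

2. Step 14 (lactone methylenation). Deprotonation may be unselective (γ-deprotonation of the ring enoate at C2), or the lactone enolate may add transannularly to C1. The fallback sets out from 22 and returns at 26 without an amide base. Carboxylation of the lactone α-position with MeOMgOCO2Me in DMF at about 120 °C, under thermodynamic control through the magnesium chelate, would give the C11 carboxylic acid F8. Decarboxylative Mannich methylenation with aqueous formaldehyde and diethylamine in buffered acetic acid would then give 26 directly.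

3. Step 21 (C8 esterification). The acetyl group may migrate from O9 to O8 under the basic acylation conditions, and acylation of the hindered C8 hydroxyl may be slow. The fallback sets out from 26 and returns at 34 by reversing the order of the two esterifications, so that no free hydroxyl sits next to the acetate under basic conditions. HF·pyridine on 26 would give the C8 alcohol F9, which still carries the C9 naphthylmethyl ether. Yamaguchi esterification with 32 via 33 would give the C8 ester F10. DDQ would give the C9 alcohol F11, and acetylation (Ac2O, pyridine) would give 34.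

Further compounds
F1 | step 12 | methyl (2E,6E)-2-formyl-7-[(2R,3S)-3-formyl-5-oxooxolan-2-yl]-6-methylhepta-2,6-dienoate | O=C[C@H]1CC(=O)O[C@@H]1/C=C(\C)CC/C=C(/C(=O)OC)C=O
F2 | step 12 | methyl (3aR,4S,5S,6E,10E,11aR)-4,5-dihydroxy-10-methyl-2-oxo-2,3,3a,4,5,8,9,11a-octahydrocyclodeca[b]furan-6-carboxylate | O[C@H]1[C@H]2CC(=O)O[C@@H]2/C=C(\C)CC/C=C(/C(=O)OC)[C@@H]1O
F3 | step 12 | 8,9-bis(triethylsilyl) ether of F2 | CC[Si](CC)(CC)O[C@H]1[C@H]2CC(=O)O[C@@H]2/C=C(\C)CC/C=C(/C(=O)OC)[C@@H]1O[Si](CC)(CC)CC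
F4 | step 12 | F3 with a dimethylaminomethyl group on C11 (C11 epimers) | CC[Si](CC)(CC)O[C@H]1[C@H]2C(CN(C)C)C(=O)O[C@@H]2/C=C(\C)CC/C=C(/C(=O)OC)[C@@H]1O[Si](CC)(CC)CC
F5 | step 12 | trimethylammonium iodide from F4 | CC[Si](CC)(CC)O[C@H]1[C@H]2C(C[N+](C)(C)C)C(=O)O[C@@H]2/C=C(\C)CC/C=C(/C(=O)OC)[C@@H]1O[Si](CC)(CC)CC.[I-]
F6 | step 12 | α-methylene lactone 8,9-bis(triethylsilyl) ether | CC[Si](CC)(CC)O[C@H]1[C@H]2C(=C)C(=O)O[C@@H]2/C=C(\C)CC/C=C(/C(=O)OC)[C@@H]1O[Si](CC)(CC)CC
F7 | step 12 | methyl (3aR,4S,5S,6E,10E,11aR)-4,5-dihydroxy-10-methyl-3-methylidene-2-oxo-2,3,3a,4,5,8,9,11a-octahydrocyclodeca[b]furan-6-carboxylate | O[C@H]1[C@H]2C(=C)C(=O)O[C@@H]2/C=C(\C)CC/C=C(/C(=O)OC)[C@@H]1O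
F8 | step 14 | 22 with a carboxylic acid group on C11 (C11 epimers) | CC[Si](CC)(CC)O[C@H]1[C@H]2C(C(=O)O)C(=O)O[C@@H]2/C=C(\C)CC/C=C(/C(=O)OC)[C@@H]1OCc1ccc2ccccc2c1
F9 | step 21 | methyl (3aR,4S,5S,6E,10E,11aR)-4-hydroxy-10-methyl-3-methylidene-5-(naphthalen-2-ylmethoxy)-2-oxo-2,3,3a,4,5,8,9,11a-octahydrocyclodeca[b]furan-6-carboxylate | O[C@H]1[C@H]2C(=C)C(=O)O[C@@H]2/C=C(\C)CC/C=C(/C(=O)OC)[C@@H]1OCc1ccc2ccccc2c1
F10 | step 21 | 8-O-[2-({[tert-butyl(dimethyl)silyl]oxy}methyl)prop-2-enoyl] ester of F9 | C=C(CO[Si](C)(C)C(C)(C)C)C(=O)O[C@H]1[C@H]2C(=C)C(=O)O[C@@H]2/C=C(\C)CC/C=C(/C(=O)OC)[C@@H]1OCc1ccc2ccccc2c1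
F11 | step 21 | C9 alcohol from F10 (C8 ester kept) | C=C(CO[Si](C)(C)C(C)(C)C)C(=O)O[C@H]1[C@H]2C(=C)C(=O)O[C@@H]2/C=C(\C)CC/C=C(/C(=O)OC)[C@@H]1O
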